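**Retrosynthetic overview**
- Last bond: C5–CH= of the enal, by Heck coupling of a C5 aryl bromide (carried from the first step) with acrolein diethyl acetal.
- Key disconnection: the 3,4-dimethoxyphenyl–C2 bond and, in the same operation, the C3–CH2O bond. A flat 2-lithiated 5-bromo-7-methoxybenzofuran, the 3,4-dimethoxyphenylboronic ester of a C2-symmetric chiral diol and a silyloxymethyl chloride are joined by an electrophile-triggered 1,2-aryl shift from boron to C2; protonolysis of the C2–B bond then gives C2–H.
- Enabling feature: the O1–C2=C3 enol-ether unit of the furan ring. C2–H is its most acidic C–H (site of lithiation and boron attachment) and C3 is its nucleophilic β-carbon; anti addition across C2=C3 turns both sp2 carbons into the two stereocentres with the trans relation of the target.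
- Ring order: both benzene rings are bought; the furan ring is closed first (step 2) and later dearomatised in place; no ring is formed after step 2.

Key step: step 4

Assumption: the diol on boron in step 4 is the enantiomer that delivers the drawn configuration (both enantiomers are equally available); the diol acts as a stoichiometric auxiliary that leaves with boron in step 5.

Step 1
Reactants: 1 4-bromo-2-methoxyphenol; 2 2-bromo-1,1-diethoxyethane
Product: 3 4-bromo-1-(2,2-diethoxyethoxy)-2-methoxybenzene
Conditions: K2CO3, KI (cat.), DMF, 120 °C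
Reagents that add atoms: none
Why: Williamson ether synthesis, in which the phenoxide displaces the primary bromide (SN2), heat and iodide catalysis compensating for the deactivating β-alkoxy groups.

Step 2
Reactants: 3 4-bromo-1-(2,2-diethoxyethoxy)-2-methoxybenzene
Product: 4 5-bromo-7-methoxy-1-benzofuran
Conditions: polyphosphoric acid, toluene, 110 °C
Reagents that add atoms: none
Why: Classical benzofuran synthesis from an aryloxyacetaldehyde acetal: the acid ionises the acetal, the oxocarbenium ion is attacked (intramolecular Friedel–Crafts) by the only free position ortho to the ether oxygen, and loss of the second ethanol aromatises the furan ring.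

Step 3
Reactants: 5 (3,4-dimethoxyphenyl)boronic acid; 6 threo-1,2-dicyclohexylethane-1,2-diol (enantiomer giving (2R,3S)-11)
Product: 7 trans-4,5-dicyclohexyl-2-(3,4-dimethoxyphenyl)-1,3,2-dioxaborolane
Conditions: toluene, reflux, Dean–Stark
Reagents that add atoms: none
Why: Boronic acid–diol esterification driven by azeotropic removal of water, which leaves the two carbinol stereocentres of the diol untouched.

Step 4
Reactants: 4 5-bromo-7-methoxy-1-benzofuran; 7 trans-4,5-dicyclohexyl-2-(3,4-dimethoxyphenyl)-1,3,2-dioxaborolane; 8 (chloromethoxy)tri(propan-2-yl)silane (TOM-Cl)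
Product: 11 {[(2R,3S)-5-bromo-2-(trans-4,5-dicyclohexyl-1,3,2-dioxaborolan-2-yl)-2-(3,4-dimethoxyphenyl)-7-methoxy-2,3-dihydro-1-benzofuran-3-yl]methoxy}tri(propan-2-yl)silane, via 2-lithio-5-bromo-7-methoxybenzofuran 9 (not isolated), via lithium borate complex 10 (not isolated)
Conditions: LDA (1.05 equiv), THF, −78 °C; then 7, −78 to 0 °C; then 8 (2.5 equiv), −78 °C to rt
Reagents that add atoms: none
Why: Proposed new method: LDA removes the most acidic proton of 4 (C2–H of the furan ring), and 9 adds to 7 to give borate 10, in which C3 (β-carbon of the O1–C2=C3 enol ether, pushed further by the anionic C2–B bond) is alkylated by the α-chloro ether 8 while the 3,4-dimethoxyphenyl group shifts from boron to C2 anti-periplanar to the incoming carbon, so that the aryl–C2 and C3–CH2O bonds form in one operation and the furan ring is dearomatised. The closest known reaction type is the electrophile-induced 1,2-metallate rearrangement of indol-2-yl and furan-2-yl boronate complexes with alkyl halides or π-allyl-palladium electrophiles (giving trans-2,3-disubstituted 2-boryl indolines) and the halogen-triggered 1,2-shift of benzofuran-2-yl boronates; it has not been shown with carbon electrophiles on benzofurans or with diol-controlled face selection. No ring is closed: the existing furan ring becomes the dihydrofuran ring in place. The trans relation between C2-aryl and C3-CH2OTIPS follows from the stereospecific anti addition across C2=C3. The absolute configuration (2R,3S) is to be set by the C2-symmetric dioxaborolane: the electrophile must reach C3 on the face syn to the dioxaborolane oxygens, which is open only in the B–C2 rotamer that turns the cyclohexyl group on the ring carbon nearer C3 away from the benzofuran, and in this rotamer of the chosen enantiomer the aryl group lies on the C2 face that leads to 2R. The step needs C3-alkylation to outrun ipso attack at C2 and attack on the dimethoxyphenyl ring, which the enol-ether/borate polarisation of C3 should secure, and any minor diastereomer still carries the diol and should be separable by chromatography at this stage.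

Step 5
Reactants: 11 {[(2R,3S)-5-bromo-2-(trans-4,5-dicyclohexyl-1,3,2-dioxaborolan-2-yl)-2-(3,4-dimethoxyphenyl)-7-methoxy-2,3-dihydro-1-benzofuran-3-yl]methoxy}tri(propan-2-yl)silane
Product: 13 [(2R,3S)-5-bromo-2-(3,4-dimethoxyphenyl)-7-methoxy-2,3-dihydro-1-benzofuran-3-yl]methanol, via desilylated boronic ester 12 (not isolated)
Conditions: TBAF·3H2O (5 equiv), THF/toluene, rt then 50 °C
Reagents that add atoms: none
Why: Fluoride first cleaves the primary TIPS ether and then activates boron (helped by the cis CH2O group, which can chelate it) for the known stereoretentive fluoride/water protodeboronation of tertiary benzylic boronic esters, so that H replaces B on the face syn to CH2OH and the aryl group ends up trans, giving (2R,3S).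

Step 6
Reactants: 13 [(2R,3S)-5-bromo-2-(3,4-dimethoxyphenyl)-7-methoxy-2,3-dihydro-1-benzofuran-3-yl]methanol; 14 3,3-diethoxyprop-1-ene
Product: 16 (2E)-3-[(2R,3S)-2-(3,4-dimethoxyphenyl)-3-(hydroxymethyl)-7-methoxy-2,3-dihydro-1-benzofuran-5-yl]prop-2-enal (4-O-methylbalanophonin), via diethyl acetal 15 (not isolated)
Conditions: Pd(OAc)2 (3 mol%), nBu4NOAc, K2CO3, KCl, DMF, 90 °C; then 2 M HCl, rt
Reagents that add atoms: water, O
Why: Mizoroki–Heck arylation of acrolein diethyl acetal under ligand-free, acetate-buffered phase-transfer conditions (which favour β-hydride elimination away from the acetal carbon), followed by acid hydrolysis of the acetal in the same flask; syn insertion and syn elimination give the E-enal, and C2 and C3 carry neither an acidic C–H nor a leaving group and are not touched.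

**Compound list**
1 | 4-bromo-2-methoxyphenol | COc1cc(Br)ccc1O | starting material
2 | 2-bromo-1,1-diethoxyethane (bromoacetaldehyde diethyl acetal) | CCOC(CBr)OCC | starting material
3 | 4-bromo-1-(2,2-diethoxyethoxy)-2-methoxybenzene | CCOC(COc1ccc(Br)cc1OC)OCC | intermediate
4 | 5-bromo-7-methoxy-1-benzofuran | COc1cc(Br)cc2ccoc12 | intermediate
5 | (3,4-dimethoxyphenyl)boronic acid | COc1ccc(B(O)O)cc1OC | starting material
6 | threo-1,2-dicyclohexylethane-1,2-diol (its hand not drawn here or in 7 and 10–12) | OC(C1CCCCC1)C(O)C1CCCCC1 | starting material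
7 | trans-4,5-dicyclohexyl-2-(3,4-dimethoxyphenyl)-1,3,2-dioxaborolane | COc1ccc(B2OC(C3CCCCC3)C(C3CCCCC3)O2)cc1OC | intermediate
8 | (chloromethoxy)tri(propan-2-yl)silane (TOM-Cl) | CC(C)[Si](OCCl)(C(C)C)C(C)C | starting material
9 | (5-bromo-7-methoxy-1-benzofuran-2-yl)lithium | COc1cc(Br)cc2cc([Li])oc12 | intermediate
10 | lithium 2-(5-bromo-7-methoxy-1-benzofuran-2-yl)-trans-4,5-dicyclohexyl-2-(3,4-dimethoxyphenyl)-1,3,2-dioxaborolan-2-uide | [Li+].COc1ccc([B-]2(c3cc4cc(Br)cc(OC)c4o3)OC(C3CCCCC3)C(C3CCCCC3)O2)cc1OC | intermediate
11 | {[(2R,3S)-5-bromo-2-(trans-4,5-dicyclohexyl-1,3,2-dioxaborolan-2-yl)-2-(3,4-dimethoxyphenyl)-7-methoxy-2,3-dihydro-1-benzofuran-3-yl]methoxy}tri(propan-2-yl)silane | COc1ccc([C@]2(B3OC(C4CCCCC4)C(C4CCCCC4)O3)Oc3c(OC)cc(Br)cc3[C@H]2CO[Si](C(C)C)(C(C)C)C(C)C)cc1OC | intermediate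
12 | [(2R,3S)-5-bromo-2-(trans-4,5-dicyclohexyl-1,3,2-dioxaborolan-2-yl)-2-(3,4-dimethoxyphenyl)-7-methoxy-2,3-dihydro-1-benzofuran-3-yl]methanol | COc1ccc([C@]2(B3OC(C4CCCCC4)C(C4CCCCC4)O3)Oc3c(OC)cc(Br)cc3[C@H]2CO)cc1OC | intermediate
13 | [(2R,3S)-5-bromo-2-(3,4-dimethoxyphenyl)-7-methoxy-2,3-dihydro-1-benzofuran-3-yl]methanol | COc1ccc([C@@H]2Oc3c(OC)cc(Br)cc3[C@H]2CO)cc1OC | intermediate
14 | 3,3-diethoxyprop-1-ene (acrolein diethyl acetal) | C=CC(OCC)OCC | starting material
15 | [(2R,3S)-5-[(1E)-3,3-diethoxyprop-1-en-1-yl]-2-(3,4-dimethoxyphenyl)-7-methoxy-2,3-dihydro-1-benzofuran-3-yl]methanol | COc1ccc([C@@H]2Oc3c(OC)cc(/C=C/C(OCC)OCC)cc3[C@H]2CO)cc1OC | intermediate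
16 | (2E)-3-[(2R,3S)-2-(3,4-dimethoxyphenyl)-3-(hydroxymethyl)-7-methoxy-2,3-dihydro-1-benzofuran-5-yl]prop-2-enal (4-O-methylbalanophonin) | COc1ccc([C@@H]2Oc3c(OC)cc(/C=C/C=O)cc3[C@H]2CO)cc1OC | target

**Step count and risks**
Total steps: 6. Longest linear sequence: 5 (steps 1, 2, 4, 5, 6; step 3 is a one-step side branch).

Steps most likely to fail:

1. Step 4 (Proposed new method). The borate may be alkylated with poor facial discrimination by the boron-bound diol, since the size of the induction is predicted and not precedented. It may also be consumed by O-alkylation or ipso substitution before the 1,2-shift takes place. The fallback uses known chemistry only, sets out from 4 and returns at 13; it gives up the aryl–C2 union and closes the C2–C3 bond instead. C2-lithiation of 4 (LDA), borylation with B(OiPr)3 and oxidative work-up (H2O2) should give 5-bromo-7-methoxy-1-benzofuran-2(3H)-one F1. Acid-catalysed methanolysis opens the lactone to methyl (5-bromo-2-hydroxy-3-methoxyphenyl)acetate F2. O-Alkylation with 3,4-dimethoxybenzyl bromide (K2CO3, acetone) gives methyl {5-bromo-2-[(3,4-dimethoxyphenyl)methoxy]-3-methoxyphenyl}acetate F3. Diazo transfer (p-ABSA, DBU, MeCN) gives the aryldiazoacetate F4. Enantioselective intramolecular C–H insertion of the rhodium carbenoid into the benzylic ether C–H bond, with the enantiomer of dirhodium tetrakis(N-phthaloyl-tert-leucinate) that sets 2R, should give the cis ester methyl (2R,3S)-5-bromo-2-(3,4-dimethoxyphenyl)-7-methoxy-2,3-dihydro-1-benzofuran-3-carboxylate F5. NaOMe in MeOH epimerises C3 to the trans ester F6, and LiBH4 reduces the ester to 13.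

2. Step 5. Configurational fidelity at C2 may be lost during C–B protonolysis (a carbanion-like pathway that protonates anti to the C3 substituent and gives the cis isomer), or C–B cleavage may stall on the electron-rich benzylic centre. The fallback sets out from 11 and returns at 13, replacing kinetic stereoretention by thermodynamic control of C2. Protodeboronation is forced under conditions that need not be stereoretentive (excess fluoride at higher temperature), giving 13 together with its C2 epimer [(2S,3S)-5-bromo-2-(3,4-dimethoxyphenyl)-7-methoxy-2,3-dihydro-1-benzofuran-3-yl]methanol F7. The mixture is then treated with catalytic acid (TFA, CH2Cl2, 0 °C), which reversibly ionises the C2–O1 bond to the 4-methoxy-stabilised benzylic cation and should funnel both epimers to the thermodynamically preferred trans compound 13 without touching C3.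

3. Step 6. Oxidative addition into the electron-rich aryl bromide may be slow, so that β-hydride elimination toward the acetal carbon (giving a saturated ester) or palladium-mediated side reactions of the free alcohol compete. The fallback sets out from 13 and returns at 16, replacing the Heck reaction by a cross-coupling that brings in the E double bond preformed. Suzuki–Miyaura coupling of 13 with commercial (E)-2-(3,3-diethoxyprop-1-en-1-yl)-4,4,5,5-tetramethyl-1,3,2-dioxaborolane (Pd(dppf)Cl2, K2CO3, dioxane/H2O, 80 °C) should give acetal 15, and dilute HCl then gives 16; no compound beyond the list is made (entry F0).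

**Further compounds**
F1 | step 4 | 5-bromo-7-methoxy-1-benzofuran-2(3H)-one | COc1cc(Br)cc2CC(=O)Oc12
F2 | step 4 | methyl (5-bromo-2-hydroxy-3-methoxyphenyl)acetate | COC(=O)Cc1cc(Br)cc(OC)c1O
F3 | step 4 | methyl {5-bromo-2-[(3,4-dimethoxyphenyl)methoxy]-3-methoxyphenyl}acetate | COC(=O)Cc1cc(Br)cc(OC)c1OCc1ccc(OC)c(OC)c1
F4 | step 4 | methyl {5-bromo-2-[(3,4-dimethoxyphenyl)methoxy]-3-methoxyphenyl}(diazo)acetate | COC(=O)C(=[N+]=[N-])c1cc(Br)cc(OC)c1OCc1ccc(OC)c(OC)c1
F5 | step 4 | methyl (2R,3S)-5-bromo-2-(3,4-dimethoxyphenyl)-7-methoxy-2,3-dihydro-1-benzofuran-3-carboxylate (cis) | COc1ccc([C@@H]2Oc3c(OC)cc(Br)cc3[C@@H]2C(=O)OC)cc1OC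
F6 | step 4 | methyl (2R,3R)-5-bromo-2-(3,4-dimethoxyphenyl)-7-methoxy-2,3-dihydro-1-benzofuran-3-carboxylate (trans) | COc1ccc([C@@H]2Oc3c(OC)cc(Br)cc3[C@H]2C(=O)OC)cc1OC
F7 | step 5 | [(2S,3S)-5-bromo-2-(3,4-dimethoxyphenyl)-7-methoxy-2,3-dihydro-1-benzofuran-3-yl]methanol (cis) | COc1ccc([C@H]2Oc3c(OC)cc(Br)cc3[C@H]2CO)cc1OC
F0 | step 6 | none | none
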